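**Minutes: the flask**

The meeting began from the left-handed product of this kinetic resolution, which read 50.3%, 50.0% and 50.4% at 1.04 d in the dawn, winter and noon runs.

the same everywhere: gas 4.8 mM (held)

| charge | left-handed substrate | right-handed substrate | free catalyst | remark | time |
|---|---|---|---|---|---|
| dawn | 7.4 mM | 7.4 mM | 2 mol% | run made earlier |  |
| winter | 16 mM | 16 mM | 2 mol% | run made earlier |  |
| noon | 11 mM | 11 mM | 3 mol% | run made earlier |  |
| flask | 11 mM | 11 mM | 2 mol% |  | 5.0 d |

| run | time / d | right-handed substrate / % | left-handed substrate / % | left-handed product / % |
|---|---|---|---|---|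
| dawn | 1.04 | 44.1 | 0 | 50.3 |
| dawn | 2.08 | 42.7 | 0 | 49.9 |
| dawn | 3.00 | 42.3 | 0 | 50.1 |
| dawn | 4.00 | 42.4 | 0 | 49.9 |
| dawn | 5.00 | 42.1 | 0.8 | 49.6 |
| winter | 1.04 | 38.7 | 0.2 | 50.0 |
| winter | 2.08 | 35.7 | 0.3 | 49.7 |
| winter | 3.00 | 35.2 | 0.2 | 49.9 |
| winter | 4.00 | 34.9 | 0 | 49.9 |
| winter | 5.00 | 35.1 | 0 | 49.7 |
| noon | 1.04 | 37.2 | 0 | 50.4 |
| noon | 2.08 | 35.1 | 0 | 50.0 |
| noon | 3.00 | 34.5 | 0 | 49.9 |
| noon | 4.00 | 34.7 | 0.4 | 50.0 |
| noon | 5.00 | 34.4 | 0 | 50.2 |

(readings scatter by 0.3 percentage points)

- free catalyst is single-handed; left-handed substrate and right-handed substrate are mirror images of each other, charged as a racemate, each of them at the stated concentration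
- at the start none of the gas is in solution

* whether the excess of right-handed substrate over left-handed substrate among what is left of the two reaches 99% by 5.0 d (no / yes)
* the highest excess of right-handed substrate over left-handed substrate among what is left of the two up to 5.0 d

The kineticist noted that right-handed substrate sinks and then stands still in the readings of the dawn, winter and noon runs. She took this as the balance of the catalyst, charged in the flask at 0.220 mM, less than the gas held at 4.8 mM or either substrate. She argued that if the loss of right-handed substrate goes in proportion to what is left of it and the catalyst has a limited life, the logarithm of that loss should scale with the catalyst charged. She therefore proposed the stall number, the natural logarithm of right-handed substrate's starting share over its last reading, per mM of catalyst charged. It read 1.16 /mM at dawn, 1.11 /mM in winter and 1.13 /mM at noon.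

On the noon value, the secretary reckoned that the flask stalls with 39.0% right-handed substrate, so the wanted excess allows 0.196% left-handed substrate, set beside a scatter of 0.3 percentage points.

A sceptic raised the dawn reading of 0.8% at 5.00 d, but the reading before it was 0%, and the last winter and noon readings were 0% and 0%.

The forecast said yes, with a top of 99.8% (range 99% to 100%), holding that “Left-handed readings are only scatter around zero, with no sustained rise”.

    free catalyst + left-handed substrate ⇌ catalyst intermediate A (K = 842 /M, k = 17300 /M/h)
    free catalyst + right-handed substrate ⇌ catalyst intermediate B (K = 144 /M, k = 78300 /M/h)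
    partner + catalyst intermediate A → free catalyst + left-handed product (k = 31700 /M/h)
    partner + catalyst intermediate B → free catalyst + right-handed product (k = 336 /M/h)
    partner → decomposed reagent (k = 0.228 /h)
    partner + free catalyst → spent catalyst (k = 43.4 /M/h)
    gas ⇌ partner, rate k7*(csat - [partner]) (kL = 1.12 /h)

The flask answered yes, with a top of 100%: left-handed substrate went through catalyst intermediate A to left-handed product, and the excess reached 99% by 0.267 d, with 47.2% right-handed substrate left. Right-handed substrate meanwhile passed through catalyst intermediate B to right-handed product as partner turned free catalyst into spent catalyst, which stood at 45.2% of the catalyst charged at 0.500 d and 98.5% at 2.50 d, the flask's own stall number came to 1.11 /mM, and right-handed substrate stood at 39.2% at 5.00 d.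

The numbers in the tables were generated by integration from invented constants, and the scatter is random.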